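The earlier runs and the new flask come from a simulation with constants of no real substance.

Follow E.

| flask | G | E | remark | time |
|---|---|---|---|---|
| dusk | 0.055 M | 0.035 M | run made earlier |  |
| eta | 0.030 M | 0.00800 M |  | 6.0 d |
| theta | 0.050 M | 0.0350 M |  | 6.0 d |

- dusk (time / d: X / %, G / %): 0.250: 24, 56; 0.417: 36, 42; 0.625: 40, 27; 1.04: 38, 18; 1.67: 34, 17; 2.50: 30, 18; 4.00: 21, 18

(readings scatter by 1.5 percentage points)



- the winner by amount of X, in percent of the G charged; "neither" if no more than 2 percentage points parts them (eta / theta / neither)
- how much X is there at the end, in percent of the G charged: eta
- how much X is there at the end, in percent of the G charged: theta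

I kept a ledger of E, which I took for the limiting reagent: in dusk the G readings lay flat near 17% from 1.67 d on, while X went on falling. X fell from 38% at 1.04 d to 21% at 4.00 d, and I read that as a first-order loss with rate constant 0.200 /d. Carried back to time zero, the X ever made in dusk came to 46.8% of the G charged, which by the charges is 73.5% of the E charged. That is the harvest, the share of the E charged that ever became X, a reading that carries the scatter. The other 26.5% of E stood in the books as unaccounted for.

Two multiplications then gave each flask. I assumed that the harvest read in dusk held in both flasks. Eta charged E at 26.7% of its G, so I put the X it made at 19.6% of its G; theta charged 70.0%, so I put its X made at 51.5%. Over 6.0 d I reckoned that a fraction 30.1% of X survived, which gave 5.91% for eta and 15.5% for theta, so I put theta higher.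

The forecast said 6.3% for eta and 15.5% for theta, winner theta, and called the reaction “limited by E running out, not by an equilibrium”. My eta figure sat slightly below its number.

The flasks gave 5.96% in eta and 13.2% in theta, so theta won.

    G ⇌ D (K = 2.00, k = 3.04 × 10⁻⁵ /s)
    E → L (k = 5.03 × 10⁻⁵ /s)
    D + L → X (k = 0.0163 /M/s)
    2 L → Z (k = 0.00590 /M/s)
    X → Q (k = 2.85 × 10⁻⁶ /s)

In theta the step from E to L had >99.9% of its turnover behind it at 3.00 d, and the step from D + L to X had passed its midpoint at 0.261 d. From 3.00 d to 6.00 d G stayed at 15.6% and D at 31.1%, while X went from 27.6% to 13.2% and Q rose from 25.7% to 40.1%. The books closed in theta with X and Q together at 76.1% of the E charged and Z at 23.9%. In eta they closed with X and Q at 90.4% and Z at 9.64%, so the harvest changed from flask to flask. My eta figure came near the flask because two errors offset: the harvest I used was lower than eta's, and my survival of 30.1% was higher than the 24.7% of X and Q that stood as X in eta.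

Take theta with 0.021 M of E instead: the harvest from dusk and my survival give 9.28%, and the computed flask holds 8.92%, with X and Q at 86.1% of the E charged.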